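## Structural features

The target is a 2,3-dihydro-1-benzofuran: a benzene ring (C3a–C7a) fused to a five-membered ether ring (O1, C2, C3). It carries a 3-oxoprop-1-en-2-yl group (an α-substituted acrolein) at C2, an acetoxy group at C3 and a 1-(tigloyloxy)ethyl group at C5. C2 (S) and C3 (R) are adjacent and trans on the small ring. The third stereocentre, (R), is the remote benzylic carbinol carbon of the C5 chain, and the tiglate double bond is E. The fragile groups are the α-methylene aldehyde (a Michael acceptor that polymerises), the C3 benzylic acetate (loss of acetic acid across C2–C3 gives an aromatic benzofuran) and the para-alkoxybenzylic tiglate (it ionises under acid). With two different esters present, late hydrolytic or strongly basic steps are excluded. The real difficulty is the trans C2/C3 oxygenated pair combined with a fixed arene pattern (O1 at C7a, C3 at C3a, the two-carbon chain at C5, para to O1) and a C2 side chain oxidised at one methyl carbon. The key step exploits the fact that this arene pattern is what a 3-alkoxy-6-acetylpyridazine leaves when an alkyne tethered through O1–C2–C3 bridges its C3 and C6 and N2 is lost. Bonds C3a–C7a and C4–C5 form, both rings close, and C2 and C3 can be set beforehand in an open chain, where an anti diol derivative corresponds to the trans ring.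

## Logic of the disconnections

27 ⇒ 26 ⇒ 25. No skeletal bond is cut: the aldehyde carbon is taken back to a primary allylic alcohol and that to its 4-methoxybenzyl ether. The enal tolerates neither heat, hydride, organometallics nor base, so it should appear only in the last flask. The demand is that ether cleavage and oxidation be neutral (DDQ, then MnO2) so that both esters and the C2–H/C3–OAc pair survive.

25 ⇒ 22 + 23. The acyl C–O bond of the tiglate is cut. This removes the second ester and the E alkene from all earlier steps. The acylation must take place at oxygen, without ionising the benzylic C–O bond.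

22 ⇒ 21. The C–H bond of the carbinol carbon is cut, leading back to the aryl methyl ketone. The remote stereocentre is thus set late, by catalyst control, and the ketone is the group that activates the key step. The reduction must leave the acetate, the ether and the 1,1-disubstituted alkene alone.

21 ⇒ 19 (through 20). C3a–C7a and C4–C5 are cut and N2 is put back, which opens both rings to an acetylpyridazinyl ether of an anti 1,2-diol monoacetate with a terminal alkyne. 19 and 21 correspond atom for atom: (3R,4S)-anti in the chain becomes (2S,3R)-trans in the ring, so no structure needs correcting. The gain is that the arene pattern follows from connectivity and no stereocentre is at stake in the ring-forming step. The demand is a neutral thermal step in which cycloaddition outruns the oxygen-to-nitrogen allyl shift and loss of acetic acid. The primary oxygen is carried as a 4-methoxybenzyl ether, which is inert at that temperature and orthogonal to the silyl groups used earlier.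

19 ⇒ 18 ⇒ 17. The acetate is taken back to the free propargylic alcohol, and that to a compound with a triisopropylsilyl ether on that oxygen and a trimethylsilyl cap on the alkyne. Both silicon groups fall in one buffered fluoride step. The demand is that no free alkoxide arises next to the activated heteroaryl ether (risk of a Smiles-type shift), hence the acetic acid buffer.

17 ⇒ 15 ⇒ 12 + 13. First the C–CH3 bond of the acetyl group is cut (nitrile plus MeMgBr), then the O–C(heteroaryl) bond (SNAr). An acetyl group on the chlorodiazine would be enolised by the alkoxide, whereas the nitrile has no α-hydrogen and activates the chloride enough for reaction at –78 °C. The demand on the SNAr step is that the alkoxide must not exchange places with its silyl neighbour. A small silyl group would migrate from the propargylic to the allylic oxygen, downhill to the more stable propargylic alkoxide. The triisopropylsilyl group and the low temperature prevent this, and the capped alkyne removes the only other acidic hydrogen.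

12 ⇒ 10 + 8 (through 11), and 10 ⇒ 9. The C–C bond between the allylic carbinol carbon and the vinyl carbon is cut. This gives an α-silyloxy aldehyde and a 2-metallated allyl ether that already holds the oxygenated methylene carbon of the side chain. The demand is Felkin–Anh (anti) addition without epimerising the aldehyde; the bulky non-chelating silyl group and the enlarged alkynyl substituent serve this.

8 ⇒ 6 ⇒ 5 ⇒ 4 ⇒ 1 + 2. The aldehyde comes from ozonolysis of a vinyl group, the silyl ether from the resolved alcohol, and the racemate from acetylide addition to the enal. The silyl cap on the alkyne gives the lipase a large group to distinguish from the vinyl group and protects the alkyne C–H through steps 6 and 7. The demand is a resolution that leaves the (S)-alcohol in high purity.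

## Other disconnections considered

Alternative 1: The cut is made at C3–C3a and O1–C2, so the arene is bought and the small ring is assembled from phenol A2 and epoxy aldehyde A3. In the forward direction the bromomagnesium salt of A2 (EtMgBr) would attack the aldehyde of A3 through its ortho carbon. K2CO3 in methanol would then make the phenoxide open the epoxide at the carbon next to the new carbinol, with inversion, to give the trans diol A1 with a 2-hydroxypropan-2-yl group at C2.
- In its favour: no ring is built at high temperature; the closure is a 5-exo opening at the less substituted epoxide carbon; the remote carbinol centre is already present in A2; C2 comes from an epoxide of known handedness; the core is reached in very few steps.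
- Against it here: the C3 configuration rests on the facial selectivity of an aryl-carbon addition to an α,β-epoxy aldehyde, a substrate-controlled event with competing chelated and open pathways. The side chain arrives as a saturated tertiary alcohol, so the target would still need regioselective dehydration towards one methyl group and allylic oxidation of the other (for example with SeO2), on a molecule that already carries an elimination-prone benzylic oxygen function.
- Comparison: Alternative 1 is better in convergence, in step count up to the core and in mildness (ionic and cold against pericyclic and hot). It is weaker in the control of C3 and in the oxidation level of the C2 chain, which the chosen plan brings in complete. Over the whole route the two should be of similar length.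

Alternative 2: O1–C2 is formed while the O1–CMe2 bond of a chroman is broken. This is a ring contraction of chromanol A5, reached from chromene A6 by Jacobsen epoxidation, opening at C4 and silylation. In the key step Tf2O and 2,6-di-tert-butyl-4-methylpyridine activate the C3 hydroxyl of A5, the ring oxygen displaces it from the rear, and the tertiary cation loses a methyl proton to give isopropenyl ketone A4.
- In its favour: the absolute configuration comes from a catalytic epoxidation of the substrate class for which that reaction is most dependable; the 1,2-shift is stereospecific, so trans A5 gives trans A4; the isopropenyl and acetyl groups are both in place; it is probably the shortest way to a 2-isopropenyl-3-oxy core.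
- Against it here: the participating ring oxygen is para to the acetyl group and therefore a weak neighbouring group. The activated chromanol has other exits (hydride shift to a chroman-4-one, elimination). Opening the epoxide at the oxygen-stabilised benzylic carbon has ionisation character and may erode the trans relation. A4 lacks the oxygen on the side-chain carbon and carries silyl where acetate is needed, so an allylic C–H oxidation and a protecting-group exchange remain.
- Comparison: Alternative 2 is better in step economy and in the reliability of its asymmetric step. It is equal in that the arene pattern raises no regiochemical question. It is weaker in that its key step is a cation rearrangement with several competing channels, and it needs a late oxidation next to sensitive groups.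

Alternative 3: C2–C3 and O1–C2 are cut, leading to aldehyde A8 and allyl bromide A9. The sulfonium ylide made in the flask from A9, a terpene-derived chiral sulfide and LiN(SiMe3)2 would add to A8 and close to the trans vinyl epoxide A10. Bu4NF would then free the phenoxide, which opens the epoxide at the allylic carbon with inversion to give A7.
- In its favour: it is highly convergent; both ring stereocentres come from one reagent-controlled step; the side chain has the right oxidation pattern from the outset, as in the chosen plan (A7 differs from 21 only by the acetate and the protecting group); temperatures are mild and the sulfide is recoverable.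
- Against it here: 2-substituted allyl ylides are less dependable than benzyl ylides in diastereo- and enantiocontrol and can undergo [2,3] shifts. The amide base meets an enolisable aryl methyl ketone. The closure is a 5-endo opening that must win over attack at the alkene terminus. An ortho-phenoxide can open a benzylic epoxide by elimination to a quinone methide, which would scramble C3. Fluoride must also distinguish the aryl from the alkyl silyl ether.
- Comparison: Alternative 3 is shorter than the chosen plan and better in that stereocontrol is by reagent. It is equal in oxidation-state logic and in the kind of intermediate reached. It is weaker in the geometric demands of the ring closure and in the number of base-sensitive sites in one flask. The chosen plan separates the stereochemical problem (open chain, early) from the ring-forming problem (neutral, thermal, no stereocentre involved).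

Key step: step 11

Assumption (chemistry): the lipase is taken to acylate the (R)-enantiomer of 4 faster (silylethynyl as the large group, vinyl as the medium group), so that 5 is the alcohol left unreacted.

## Route

Step 1
Reactants: 1 ethynyl(trimethyl)silane; 2 prop-2-enal (acrolein)
Product: 4 rac-5-(trimethylsilyl)pent-1-en-4-yn-3-ol, via lithium (trimethylsilyl)acetylide 3 (not isolated)
Conditions: n-BuLi, THF, –78 °C; then 2, –78 °C; aq. NH4Cl
Reagents that add atoms: none
Why: 1,2-Addition of a lithium acetylide to an enal; the hard acetylide attacks the carbonyl carbon at low temperature. The silyl cap on the alkyne is kept on purpose for steps 2, 6 and 7.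

Step 2
Reactants: 4 rac-5-(trimethylsilyl)pent-1-en-4-yn-3-ol
Product: 5 (3S)-5-(trimethylsilyl)pent-1-en-4-yn-3-ol
Conditions: Amano lipase PS (immobilised), vinyl acetate, hexane, 30 °C, run past half conversion
Reagents that add atoms: none
Why: Lipase-catalysed kinetic resolution by irreversible transesterification; by the empirical size rule for secondary alcohols the (R)-alcohol is acetylated and (S)-5 is left. Because the wanted enantiomer is the slow one, its purity should rise as conversion is pushed further.

Step 3
Reactants: 5 (3S)-5-(trimethylsilyl)pent-1-en-4-yn-3-ol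
Product: 6 triisopropyl{[(3S)-5-(trimethylsilyl)pent-1-en-4-yn-3-yl]oxy}silane
Conditions: i-Pr3SiOTf, 2,6-lutidine, CH2Cl2, 0 °C
Reagents that add atoms: triisopropylsilyl trifluoromethanesulfonate, CC(C)[Si](C(C)C)(C(C)C)OS(=O)(=O)C(F)(F)F
Why: Silylation of a secondary alcohol with a silyl triflate; no bond to the stereocentre is touched. The bulky, non-chelating, migration-resistant silyl group is chosen for what it must do in steps 6 and 7.

Step 4
Reactants: 6 triisopropyl{[(3S)-5-(trimethylsilyl)pent-1-en-4-yn-3-yl]oxy}silane
Product: 8 (2R)-2-[(triisopropylsilyl)oxy]-4-(trimethylsilyl)but-3-ynal, via 1,2,4-trioxolane ozonide 7 (not isolated)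
Conditions: O3, CH2Cl2, –78 °C, stopped at the first blue tint; PPh3, –78 °C → rt; used crude
Reagents that add atoms: ozone, [O-][O+]=O
Why: Ozonolysis with reductive work-up; the vinyl group reacts far faster with ozone than the silylated alkyne. The stereocentre is untouched (the descriptor changes from S to R only because formyl outranks alkynyl), and the neutral work-up spares the epimerisable α-carbon.

Step 5
Reactants: 9 2-bromoprop-2-en-1-ol
Product: 10 1-{[(2-bromoprop-2-en-1-yl)oxy]methyl}-4-methoxybenzene
Conditions: NaH, THF, 0 °C; 4-methoxybenzyl chloride, Bu4NI (cat.), 0 °C → rt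
Reagents that add atoms: 4-methoxybenzyl chloride, COc1ccc(CCl)cc1
Why: Williamson ether synthesis; the vinyl bromide is inert to the alkoxide at this temperature. The benzyl-type ether is chosen because it survives t-BuLi, fluoride and 185 °C and is removed oxidatively at the end.

Step 6
Reactants: 10 1-{[(2-bromoprop-2-en-1-yl)oxy]methyl}-4-methoxybenzene; 8 (2R)-2-[(triisopropylsilyl)oxy]-4-(trimethylsilyl)but-3-ynal
Product: 12 (3S,4R)-1-[(4-methoxybenzyl)oxy]-2-methylidene-4-[(triisopropylsilyl)oxy]-6-(trimethylsilyl)hex-5-yn-3-ol (3,4-anti), via 2-lithioallyl ether 11 (not isolated)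
Conditions: t-BuLi (2 equiv), Et2O, –78 °C; then 8, –78 °C; aq. NH4Cl
Reagents that add atoms: none
Why: Bromine–lithium exchange, then Felkin–Anh addition of the alkenyllithium to an α-silyloxy aldehyde: the nucleophile enters anti to the C–OSi bond and past the hydrogen rather than the silylalkynyl group. This sets the new carbinol centre (the future C2) anti to the existing one (the future C3). The bulky silyl group suppresses chelation, the capped alkyne offers no acidic hydrogen, and the low temperature keeps both the aldehyde and the β-alkoxy vinyllithium intact.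

Step 7
Reactants: 12 (3S,4R)-1-[(4-methoxybenzyl)oxy]-2-methylidene-4-[(triisopropylsilyl)oxy]-6-(trimethylsilyl)hex-5-yn-3-ol; 13 6-chloropyridazine-3-carbonitrile
Product: 15 6-{[(3S,4R)-1-[(4-methoxybenzyl)oxy]-2-methylidene-4-[(triisopropylsilyl)oxy]-6-(trimethylsilyl)hex-5-yn-3-yl]oxy}pyridazine-3-carbonitrile, via potassium alkoxide 14 (not isolated)
Conditions: KN(SiMe3)2 (1 equiv), THF, –78 °C; then 13, –78 → –40 °C
Reagents that add atoms: none
Why: Nucleophilic aromatic substitution (addition–elimination) at the chlorine-bearing carbon of a diazine activated by both ring nitrogens and the para nitrile; the bond forms at oxygen, so the carbinol configuration is retained. The nitrile has no α-hydrogen, which an acetyl group would have, and makes the chloride reactive at –78 °C. At that temperature, with a triisopropylsilyl neighbour, the alkoxide should not undergo the 1,2 oxygen-to-oxygen silyl shift.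

Step 8
Reactants: 15 6-{[(3S,4R)-1-[(4-methoxybenzyl)oxy]-2-methylidene-4-[(triisopropylsilyl)oxy]-6-(trimethylsilyl)hex-5-yn-3-yl]oxy}pyridazine-3-carbonitrile
Product: 17 1-(6-{[(3S,4R)-1-[(4-methoxybenzyl)oxy]-2-methylidene-4-[(triisopropylsilyl)oxy]-6-(trimethylsilyl)hex-5-yn-3-yl]oxy}pyridazin-3-yl)ethanone, via bromomagnesium ketimine 16 (not isolated)
Conditions: MeMgBr, THF, –40 → 0 °C; then 1 M HCl, 0 °C
Reagents that add atoms: methylmagnesium bromide, C[Mg]Br; water, O
Why: Grignard addition to a heteroaryl nitrile gives the N-magnesio ketimine, which cannot take up a second equivalent and is hydrolysed to the methyl ketone on acidic work-up. The alkoxy group makes the ring a poorer acceptor than the nitrile, and the silyl ether, silylalkyne, alkene and benzyl ether are inert.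

Step 9
Reactants: 17 1-(6-{[(3S,4R)-1-[(4-methoxybenzyl)oxy]-2-methylidene-4-[(triisopropylsilyl)oxy]-6-(trimethylsilyl)hex-5-yn-3-yl]oxy}pyridazin-3-yl)ethanone
Product: 18 1-(6-{[(3R,4S)-3-hydroxy-6-[(4-methoxybenzyl)oxy]-5-methylidenehex-1-yn-4-yl]oxy}pyridazin-3-yl)ethanone
Conditions: Bu4NF, AcOH (1:1, 3 equiv), THF, 0 °C → rt
Reagents that add atoms: none
Why: Buffered fluoride cleaves the secondary O–Si bond and the C(sp)–Si bond in one operation and leaves the 4-methoxybenzyl ether alone. The acetic acid keeps the freed oxygen protonated, which prevents aldol chemistry at the acetyl group and a Smiles-type oxygen-to-oxygen shift of the activated heteroaryl group.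

Step 10
Reactants: 18 1-(6-{[(3R,4S)-3-hydroxy-6-[(4-methoxybenzyl)oxy]-5-methylidenehex-1-yn-4-yl]oxy}pyridazin-3-yl)ethanone
Product: 19 (3R,4S)-4-[(6-acetylpyridazin-3-yl)oxy]-6-[(4-methoxybenzyl)oxy]-5-methylidenehex-1-yn-3-yl acetate
Conditions: Ac2O, pyridine, DMAP (cat.), CH2Cl2, 0 °C → rt
Reagents that add atoms: acetic anhydride, CC(=O)OC(C)=O
Why: DMAP-catalysed acylation of the propargylic alcohol; the medium is not basic enough to form the alkoxide, so the heteroaryl ether stays in place. The C3 acetate of the target is installed here and is not touched again.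

Step 11
Reactants: 19 (3R,4S)-4-[(6-acetylpyridazin-3-yl)oxy]-6-[(4-methoxybenzyl)oxy]-5-methylidenehex-1-yn-3-yl acetate
Product: 21 (2S,3R)-5-acetyl-2-{3-[(4-methoxybenzyl)oxy]prop-1-en-2-yl}-2,3-dihydro-1-benzofuran-3-yl acetate, via 2,3-diazabicyclo[2.2.2]octatriene cycloadduct 20 (not isolated)
Conditions: 1,3,5-triisopropylbenzene (0.01 M), BHT (cat.), Ar, base-washed glass, 185 °C
Reagents that add atoms: none
Why: The acetyl-substituted 1,2-diazine (LUMO lowered by the acetyl group) is the 4π partner and the tethered terminal alkyne the 2π partner of an intramolecular inverse-electron-demand [4+2] cycloaddition. The internal alkyne carbon bonds to the oxygen-bearing ring carbon (C3a–C7a) and the terminal one to the acetyl-bearing carbon (C4–C5), giving the bridged azo compound 20. Compound 20 at once loses N2 by retro-[4+2], which makes the step irreversible and leaves the benzene ring. The closest known reaction type is the thermal cyclisation of 3-(alk-3-ynyloxy)pyridazines to 2,3-dihydrobenzofurans. The dihydrofuran ring closes as the five-membered tether ring of the cycloaddition (three-atom O1–C2–C3 tether), and the carbocycle closes as the cycloaddition ring itself and aromatises on loss of N2. No stereocentre is created: C2 and C3 sit on the tether, no bond to either is broken, and the anti relation in 19 becomes the trans relation in 21. Regiochemistry needs no control because the tether allows one orientation only, and the 1,1-disubstituted alkene, two atoms from the ring, cannot reach across it. The selectivity needed is between pathways: cycloaddition must be faster than the [3,3] shift of the allylic carbon from oxygen to ring nitrogen and faster than loss of acetic acid. The acetyl group, the unhindered terminal alkyne, the two tether substituents that favour the folded rotamer, exclusion of acid and the lowest workable temperature are what should secure this.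

Step 12
Reactants: 21 (2S,3R)-5-acetyl-2-{3-[(4-methoxybenzyl)oxy]prop-1-en-2-yl}-2,3-dihydro-1-benzofuran-3-yl acetate
Product: 22 (2S,3R)-5-[(1R)-1-hydroxyethyl]-2-{3-[(4-methoxybenzyl)oxy]prop-1-en-2-yl}-2,3-dihydro-1-benzofuran-3-yl acetate
Conditions: RuCl[(R,R)-TsDPEN](p-cymene) (cat.), HCO2H/Et3N (5:2), rt
Reagents that add atoms: none
Why: Noyori asymmetric transfer hydrogenation of an aryl methyl ketone; the (R,R)-ligand delivers hydride to the face that gives the (R)-carbinol, as with acetophenone, and formic acid makes the reduction of this electron-rich ketone irreversible. Control is by the catalyst, so the two ring stereocentres have no influence, and the esters, the ether and the isolated alkene are not reduced.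

Step 13
Reactants: 22 (2S,3R)-5-[(1R)-1-hydroxyethyl]-2-{3-[(4-methoxybenzyl)oxy]prop-1-en-2-yl}-2,3-dihydro-1-benzofuran-3-yl acetate; 23 tiglic acid [(2E)-2-methylbut-2-enoic acid]
Product: 25 (1R)-1-[(2S,3R)-3-acetoxy-2-{3-[(4-methoxybenzyl)oxy]prop-1-en-2-yl}-2,3-dihydro-1-benzofuran-5-yl]ethyl (2E)-2-methylbut-2-enoate, via mixed trichlorobenzoic anhydride 24 (not isolated)
Conditions: 23, 2,4,6-Cl3C6H2COCl, Et3N, THF, rt; then 22, DMAP, toluene, rt
Reagents that add atoms: none
Why: Yamaguchi esterification; DMAP attacks the less hindered tigloyl carbonyl of 24 and the acylpyridinium acylates the benzylic alcohol at oxygen, so the carbinol configuration is retained. The E alkene is the stable isomer, and no strong acid or base meets the acetate.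

Step 14
Reactants: 25 (1R)-1-[(2S,3R)-3-acetoxy-2-{3-[(4-methoxybenzyl)oxy]prop-1-en-2-yl}-2,3-dihydro-1-benzofuran-5-yl]ethyl (2E)-2-methylbut-2-enoate
Product: 26 (1R)-1-[(2S,3R)-3-acetoxy-2-(3-hydroxyprop-1-en-2-yl)-2,3-dihydro-1-benzofuran-5-yl]ethyl (2E)-2-methylbut-2-enoate
Conditions: DDQ, CH2Cl2/pH 7 buffer, 0 °C → rt
Reagents that add atoms: none
Why: Oxidative cleavage of a 4-methoxybenzyl ether: hydride abstraction from the electron-rich benzylic CH2, then hydrolysis of the oxocarbenium ion. The benzylic C–H bonds of the substrate itself carry acyloxy groups, which disfavour hydride loss, and the buffer keeps the acidic hydroquinone from ionising the benzylic esters.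

Step 15
Reactants: 26 (1R)-1-[(2S,3R)-3-acetoxy-2-(3-hydroxyprop-1-en-2-yl)-2,3-dihydro-1-benzofuran-5-yl]ethyl (2E)-2-methylbut-2-enoate
Product: 27 (1R)-1-[(2S,3R)-3-acetoxy-2-(3-oxoprop-1-en-2-yl)-2,3-dihydro-1-benzofuran-5-yl]ethyl (2E)-2-methylbut-2-enoate (target)
Conditions: MnO2 (activated, excess), CH2Cl2, rt
Reagents that add atoms: none
Why: MnO2 oxidises allylic alcohols selectively under neutral, heterogeneous conditions. The 2-substituted allylic alcohol should give the α-methylene aldehyde without touching the esters or the C2–H, and filtration is the whole work-up.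

## Compound list

1 | ethynyl(trimethyl)silane | C#C[Si](C)(C)C | starting material
2 | prop-2-enal (acrolein) | C=CC=O | starting material
3 | lithium (trimethylsilyl)acetylide | [Li]C#C[Si](C)(C)C | intermediate (not isolated)
4 | rac-5-(trimethylsilyl)pent-1-en-4-yn-3-ol | C=CC(O)C#C[Si](C)(C)C | intermediate
5 | (3S)-5-(trimethylsilyl)pent-1-en-4-yn-3-ol | C=C[C@H](O)C#C[Si](C)(C)C | intermediate
6 | triisopropyl{[(3S)-5-(trimethylsilyl)pent-1-en-4-yn-3-yl]oxy}silane | C=C[C@H](O[Si](C(C)C)(C(C)C)C(C)C)C#C[Si](C)(C)C | intermediate
7 | triisopropyl{[(1R)-1-(1,2,4-trioxolan-3-yl)-3-(trimethylsilyl)prop-2-yn-1-yl]oxy}silane (ozonide, either configuration at the trioxolane carbon) | O1COOC1[C@H](O[Si](C(C)C)(C(C)C)C(C)C)C#C[Si](C)(C)C | intermediate (not isolated)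
8 | (2R)-2-[(triisopropylsilyl)oxy]-4-(trimethylsilyl)but-3-ynal | O=C[C@H](O[Si](C(C)C)(C(C)C)C(C)C)C#C[Si](C)(C)C | intermediate
9 | 2-bromoprop-2-en-1-ol | C=C(Br)CO | starting material
10 | 1-{[(2-bromoprop-2-en-1-yl)oxy]methyl}-4-methoxybenzene | C=C(Br)COCc1ccc(OC)cc1 | intermediate
11 | {3-[(4-methoxybenzyl)oxy]prop-1-en-2-yl}lithium | [Li]C(=C)COCc1ccc(OC)cc1 | intermediate (not isolated)
12 | (3S,4R)-1-[(4-methoxybenzyl)oxy]-2-methylidene-4-[(triisopropylsilyl)oxy]-6-(trimethylsilyl)hex-5-yn-3-ol | O[C@@H](C(=C)COCc1ccc(OC)cc1)[C@H](O[Si](C(C)C)(C(C)C)C(C)C)C#C[Si](C)(C)C | intermediate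
13 | 6-chloropyridazine-3-carbonitrile | N#Cc1ccc(Cl)nn1 | starting material
14 | potassium (3S,4R)-1-[(4-methoxybenzyl)oxy]-2-methylidene-4-[(triisopropylsilyl)oxy]-6-(trimethylsilyl)hex-5-yn-3-olate | [K+].[O-][C@@H](C(=C)COCc1ccc(OC)cc1)[C@H](O[Si](C(C)C)(C(C)C)C(C)C)C#C[Si](C)(C)C | intermediate (not isolated)
15 | 6-{[(3S,4R)-1-[(4-methoxybenzyl)oxy]-2-methylidene-4-[(triisopropylsilyl)oxy]-6-(trimethylsilyl)hex-5-yn-3-yl]oxy}pyridazine-3-carbonitrile | N#Cc1ccc(O[C@@H](C(=C)COCc2ccc(OC)cc2)[C@H](O[Si](C(C)C)(C(C)C)C(C)C)C#C[Si](C)(C)C)nn1 | intermediate
16 | N-bromomagnesio ketimine of 17 (C=N–MgBr in place of C=O) | CC(=N[Mg]Br)c1ccc(O[C@@H](C(=C)COCc2ccc(OC)cc2)[C@H](O[Si](C(C)C)(C(C)C)C(C)C)C#C[Si](C)(C)C)nn1 | intermediate (not isolated)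
17 | 1-(6-{[(3S,4R)-1-[(4-methoxybenzyl)oxy]-2-methylidene-4-[(triisopropylsilyl)oxy]-6-(trimethylsilyl)hex-5-yn-3-yl]oxy}pyridazin-3-yl)ethanone | CC(=O)c1ccc(O[C@@H](C(=C)COCc2ccc(OC)cc2)[C@H](O[Si](C(C)C)(C(C)C)C(C)C)C#C[Si](C)(C)C)nn1 | intermediate
18 | 1-(6-{[(3R,4S)-3-hydroxy-6-[(4-methoxybenzyl)oxy]-5-methylidenehex-1-yn-4-yl]oxy}pyridazin-3-yl)ethanone | CC(=O)c1ccc(O[C@@H](C(=C)COCc2ccc(OC)cc2)[C@H](O)C#C)nn1 | intermediate
19 | (3R,4S)-4-[(6-acetylpyridazin-3-yl)oxy]-6-[(4-methoxybenzyl)oxy]-5-methylidenehex-1-yn-3-yl acetate | CC(=O)c1ccc(O[C@@H](C(=C)COCc2ccc(OC)cc2)[C@H](OC(C)=O)C#C)nn1 | intermediate (key-step precursor)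
20 | bridged [4+2] adduct: 2,3-diazabicyclo[2.2.2]octa-2,5,7-triene with acetyl at C1, the ether oxygen at C4 and the O–CH–CH(OAc) tether joining C4 to C5 (either bridgehead diastereomer) | CC(=O)C12C=CC3(N=N1)O[C@@H](C(=C)COCc4ccc(OC)cc4)[C@H](OC(C)=O)C3=C2 | intermediate (not isolated)
21 | (2S,3R)-5-acetyl-2-{3-[(4-methoxybenzyl)oxy]prop-1-en-2-yl}-2,3-dihydro-1-benzofuran-3-yl acetate | C=C(COCc3ccc(OC)cc3)[C@@H]1Oc2ccc(C(C)=O)cc2[C@H]1OC(C)=O | intermediate (key-step product)
22 | (2S,3R)-5-[(1R)-1-hydroxyethyl]-2-{3-[(4-methoxybenzyl)oxy]prop-1-en-2-yl}-2,3-dihydro-1-benzofuran-3-yl acetate | C=C(COCc3ccc(OC)cc3)[C@@H]1Oc2ccc([C@@H](C)O)cc2[C@H]1OC(C)=O | intermediate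
23 | tiglic acid, (2E)-2-methylbut-2-enoic acid | C/C=C(\C)C(=O)O | starting material
24 | (2E)-2-methylbut-2-enoic 2,4,6-trichlorobenzoic anhydride | C/C=C(\C)C(=O)OC(=O)c1c(Cl)cc(Cl)cc1Cl | intermediate (not isolated)
25 | (1R)-1-[(2S,3R)-3-acetoxy-2-{3-[(4-methoxybenzyl)oxy]prop-1-en-2-yl}-2,3-dihydro-1-benzofuran-5-yl]ethyl (2E)-2-methylbut-2-enoate | C=C(COCc3ccc(OC)cc3)[C@@H]1Oc2ccc([C@@H](C)OC(=O)/C(C)=C/C)cc2[C@H]1OC(C)=O | intermediate
26 | (1R)-1-[(2S,3R)-3-acetoxy-2-(3-hydroxyprop-1-en-2-yl)-2,3-dihydro-1-benzofuran-5-yl]ethyl (2E)-2-methylbut-2-enoate | C=C(CO)[C@@H]1Oc2ccc([C@@H](C)OC(=O)/C(C)=C/C)cc2[C@H]1OC(C)=O | intermediate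
27 | (1R)-1-[(2S,3R)-3-acetoxy-2-(3-oxoprop-1-en-2-yl)-2,3-dihydro-1-benzofuran-5-yl]ethyl (2E)-2-methylbut-2-enoate | C=C(C=O)[C@@H]1Oc2ccc([C@@H](C)OC(=O)/C(C)=C/C)cc2[C@H]1OC(C)=O | target

## Step count and least certain steps

Total: 15 steps. Longest linear sequence: 14 steps (steps 1–4 and 6–15; step 5 is the side branch).

Step 11 (key step). What may go wrong: the thermal [3,3] shift of the allylic carbon from the ether oxygen to the neighbouring ring nitrogen may compete with the cycloaddition, and acetic acid may be lost from the propargylic or benzylic acetate at the temperature required. All of these are unimolecular, so dilution cannot separate them. Fallback (sets out from 17, returns at 21): the ring is built before the ester exists, with a bulkier and thermally inert group on the propargylic oxygen.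
- Treatment of 17 with Bu4NF/AcOH (1 equiv each, THF, –20 °C) should remove only the alkynyl silicon and give 1-(6-{[(3R,4S)-6-[(4-methoxybenzyl)oxy]-5-methylidene-3-[(triisopropylsilyl)oxy]hex-1-yn-4-yl]oxy}pyridazin-3-yl)ethanone F1.
- Heating F1 as in step 11 should give 1-[(2S,3R)-2-{3-[(4-methoxybenzyl)oxy]prop-1-en-2-yl}-3-[(triisopropylsilyl)oxy]-2,3-dihydro-1-benzofuran-5-yl]ethanone F2.
- Bu4NF/AcOH at room temperature should then free 1-[(2S,3R)-3-hydroxy-2-{3-[(4-methoxybenzyl)oxy]prop-1-en-2-yl}-2,3-dihydro-1-benzofuran-5-yl]ethanone F3, and Ac2O/pyridine/DMAP converts F3 into 21.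
- The silyloxy group removes the elimination-prone ester from the hot step and adds to the conformational bias towards the folded rotamer. It does not change the intrinsic rate of the allyl shift; if that still dominates, the remedy lies in one of the other disconnections.

Step 6. What may go wrong: epimerisation of 8 at its doubly activated α-carbon under the basic organolithium, and weak facial discrimination because the alkynyl group is a slim "medium" substituent. Fallback (sets out from 10 and 8, returns at 12): a Ni/Cr-mediated coupling of the vinyl bromide with the aldehyde (CrCl2, catalytic NiCl2, a chiral sulfonamide ligand, MeCN, rt). The organochromium species is not basic, so 8 should keep its configuration, and the ligand, chosen to reinforce the Felkin sense, takes over facial control. No new isolable compound arises.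

Step 8. What may go wrong: addition of the Grignard reagent to the electron-poor diazine ring instead of the nitrile, or incomplete hydrolysis of the ketimine. Fallback (sets out from 12, returns at 17): the acetyl group is brought in masked as an enol ether, so no organometallic reagent meets the diazine.
- 3-Chloro-6-(1-ethoxyethenyl)pyridazine F4 is made from 3,6-dichloropyridazine and tributyl(1-ethoxyethenyl)stannane by Stille coupling (Pd(PPh3)2Cl2 cat.). It has no enolisable hydrogen.
- The potassium alkoxide 14 should displace its chloride at 0 °C to room temperature. The triisopropylsilyl group is what makes this slower substitution tolerable. The product is 3-(1-ethoxyethenyl)-6-{[(3S,4R)-1-[(4-methoxybenzyl)oxy]-2-methylidene-4-[(triisopropylsilyl)oxy]-6-(trimethylsilyl)hex-5-yn-3-yl]oxy}pyridazine F5.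
- Dilute HCl in THF hydrolyses the enol ether of F5 to 17.

Step 2. What may go wrong: insufficient discrimination by the enzyme between the two unsaturated substituents, so that the recovered alcohol is not enantiomerically pure enough.

## Further compounds

F1 | step 11 | 1-(6-{[(3R,4S)-6-[(4-methoxybenzyl)oxy]-5-methylidene-3-[(triisopropylsilyl)oxy]hex-1-yn-4-yl]oxy}pyridazin-3-yl)ethanone | CC(=O)c1ccc(O[C@@H](C(=C)COCc2ccc(OC)cc2)[C@H](O[Si](C(C)C)(C(C)C)C(C)C)C#C)nn1
F2 | step 11 | 1-[(2S,3R)-2-{3-[(4-methoxybenzyl)oxy]prop-1-en-2-yl}-3-[(triisopropylsilyl)oxy]-2,3-dihydro-1-benzofuran-5-yl]ethanone | C=C(COCc3ccc(OC)cc3)[C@@H]1Oc2ccc(C(C)=O)cc2[C@H]1O[Si](C(C)C)(C(C)C)C(C)C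
F3 | step 11 | 1-[(2S,3R)-3-hydroxy-2-{3-[(4-methoxybenzyl)oxy]prop-1-en-2-yl}-2,3-dihydro-1-benzofuran-5-yl]ethanone | C=C(COCc3ccc(OC)cc3)[C@@H]1Oc2ccc(C(C)=O)cc2[C@H]1O
F0 | step 6 | none | none
F4 | step 8 | 3-chloro-6-(1-ethoxyethenyl)pyridazine | CCOC(=C)c1ccc(Cl)nn1
F5 | step 8 | 3-(1-ethoxyethenyl)-6-{[(3S,4R)-1-[(4-methoxybenzyl)oxy]-2-methylidene-4-[(triisopropylsilyl)oxy]-6-(trimethylsilyl)hex-5-yn-3-yl]oxy}pyridazine | CCOC(=C)c1ccc(O[C@@H](C(=C)COCc2ccc(OC)cc2)[C@H](O[Si](C(C)C)(C(C)C)C(C)C)C#C[Si](C)(C)C)nn1
A1 | alternative 1 | (2R,3R)-5-[(1R)-1-(tert-butyldimethylsilyloxy)ethyl]-2-(2-hydroxypropan-2-yl)-2,3-dihydro-1-benzofuran-3-ol | CC(C)(O)[C@@H]1Oc2ccc([C@@H](C)O[Si](C)(C)C(C)(C)C)cc2[C@H]1O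
A2 | alternative 1 | 4-[(1R)-1-(tert-butyldimethylsilyloxy)ethyl]phenol | C[C@@H](O[Si](C)(C)C(C)(C)C)c1ccc(O)cc1
A3 | alternative 1 | (2R)-3,3-dimethyloxirane-2-carbaldehyde | O=C[C@@H]1OC1(C)C
A4 | alternative 2 | 1-[(2S,3R)-3-(tert-butyldimethylsilyloxy)-2-(prop-1-en-2-yl)-2,3-dihydro-1-benzofuran-5-yl]ethanone | C=C(C)[C@@H]1Oc2ccc(C(C)=O)cc2[C@H]1O[Si](C)(C)C(C)(C)C
A5 | alternative 2 | 1-[(3S,4R)-4-(tert-butyldimethylsilyloxy)-3-hydroxy-2,2-dimethyl-3,4-dihydro-2H-chromen-6-yl]ethanone | CC(=O)c1ccc2c(c1)[C@@H](O[Si](C)(C)C(C)(C)C)[C@H](O)C(C)(C)O2
A6 | alternative 2 | 1-(2,2-dimethyl-2H-chromen-6-yl)ethanone | CC(=O)c1ccc2c(c1)C=CC(C)(C)O2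
A7 | alternative 3 | 1-[(2S,3R)-2-[3-(tert-butyldimethylsilyloxy)prop-1-en-2-yl]-3-hydroxy-2,3-dihydro-1-benzofuran-5-yl]ethanone | C=C(CO[Si](C)(C)C(C)(C)C)[C@@H]1Oc2ccc(C(C)=O)cc2[C@H]1O
A8 | alternative 3 | 5-acetyl-2-(tert-butyldimethylsilyloxy)benzaldehyde | CC(=O)c1ccc(O[Si](C)(C)C(C)(C)C)c(C=O)c1
A9 | alternative 3 | {[2-(bromomethyl)prop-2-en-1-yl]oxy}(tert-butyl)dimethylsilane | C=C(CBr)CO[Si](C)(C)C(C)(C)C
A10 | alternative 3 | 1-{3-[(2R,3R)-3-[3-(tert-butyldimethylsilyloxy)prop-1-en-2-yl]oxiran-2-yl]-4-(tert-butyldimethylsilyloxy)phenyl}ethanone | CC(=O)c1ccc(O[Si](C)(C)C(C)(C)C)c(c1)[C@H]1O[C@@H]1C(=C)CO[Si](C)(C)C(C)(C)C
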